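The data stem from a simulated flask from invented constants, noise included.

If the new recipes differ from the spring and winter runs in the charge of starting material, and keep the same feed, partner, protic impurity and free catalyst, the asked row turns on how the fraction of the charge ending as target moves with that charge.

common to all: partner 0.475 M

| run | starting material | second substrate | protic impurity | free catalyst | remark | time |
|---|---|---|---|---|---|---|
| spring | 0.014 M | 0.25 M (fed, over 4.0 min) | 0.50 M | 1 mM | run made earlier |  |
| winter | 0.42 M | 0.25 M (fed, over 4.0 min) | 0.50 M | 1 mM | run made earlier |  |
| Friday's | 0.020 M | 0.250 M (fed, over 4.0 min) | 0.500 M | 1.0 mM |  | 10 min |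
| Wednesday's | 0.060 M | 0.250 M (fed, over 4.0 min) | 0.500 M | 1.0 mM |  | 10 min |
| Saturday's | 0.15 M | 0.250 M (fed, over 4.0 min) | 0.500 M | 1.0 mM |  | 10 min |
| Thursday's | 0.50 M | 0.250 M (fed, over 4.0 min) | 0.500 M | 1.0 mM |  | 10 min |

| run | time / min | target / % |
|---|---|---|
| spring | 2.00 | 4.5 |
| spring | 4.00 | 6.8 |
| spring | 6.00 | 7.1 |
| spring | 8.00 | 10.6 |
| spring | 10.0 | 12.5 |
| winter | 2.00 | 1.8 |
| winter | 4.00 | 5.1 |
| winter | 6.00 | 7.4 |
| winter | 8.00 | 6.3 |
| winter | 10.0 | 7.9 |

(readings scatter by 1 percentage point)

- amount of target at the end, in percent of the starting material charged for Friday's, Wednesday's, Saturday's, Thursday's, in this order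
- how that number moves from the first to the last of them (rises all the way / rises, then falls / hardly changes / falls all the way / falls, then rises)

- the numbers in the tables scatter with a standard deviation of 1 percentage point
- "hardly changes" means that all values lie within two and a half points (for a concentration: within two and a half percent of the largest)

I assume that a rival one order higher in starting material competes with the way to target. The end fraction is then the dilute fraction divided by one plus the charge over a competition charge, and the two last readings set both constants. I first ask which reading matters. An error of 1 percentage point in winter's last reading moves my Thursday's figure by 1.1 points, but the same error in spring's last reading moves it by 0.063 points. Spring's reading instead carries Friday's figure, which it moves by 0.97 points. The shared charges need no value of their own, since both readings already carry them.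

Read off these two scattered readings, the number itself is 0.683 M, the competition charge, with a dilute fraction of 12.8%. My row is therefore 12.4%, 11.7%, 10.5% and 7.37%.

The forecast gives 12.3%, 12%, 11% and 6.7%, and says the row falls all the way. Its ground differs from mine: “That suggests a reagent available in a fixed absolute amount”. My Thursday's figure is higher than the forecast's.

The flask gives 12.0%, 11.6%, 10.7% and 8.31%, and the row falls all the way.

    starting material + free catalyst ⇌ catalyst intermediate A (K = 1.10 M⁻¹, k = 80.0 M⁻¹ min⁻¹)
    partner + catalyst intermediate A → free catalyst + target (k = 92.0 M⁻¹ min⁻¹)
    second substrate + free catalyst ⇌ catalyst intermediate B (K = 8.80 M⁻¹, k = 130 M⁻¹ min⁻¹)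
    partner + catalyst intermediate B → free catalyst + second product (k = 27.0 M⁻¹ min⁻¹)
    partner + protic impurity → quenched reagent (k = 0.140 M⁻¹ min⁻¹)
    catalyst intermediate A → spent catalyst (k = 0.0210 min⁻¹)
    2 starting material → self-condensation product (k = 0.0540 M⁻¹ min⁻¹)

Thursday's result stands 0.94 points above my figure. Put through the same quantity, Friday's and Thursday's results give a competition charge of 1.06 M. That value returns 10.7% for Saturday's flask, which holds 10.7%. One reason for the fall, though not shown to be the main one, is the way back from catalyst intermediate B to second substrate and free catalyst: in the run without it, the fall from Friday's to Thursday's is 2.1 points instead of 3.7 points.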